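**Strategy.** The route rests on disconnecting the CH2–C(=O) bond of the β-aryloxy ketone array O-1–C-2–CH2–C(=O) at the quaternary C-2 of the pyran ring. The precursor is an aryl ester: phenol 5, carrying a 3-methylbut-3-enyl chain, acylated by the enantiopure cyclopentylacetic acid 18. A palladium–carbene catalyst is proposed to add the ester C(acyl)–O bond across the 1,1-disubstituted alkene (intramolecular oxyacylation). This one operation consumes the ester tether, forms the C–C bond that unites the two fragments, closes the pyran ring through O-1–C-2 and creates the quaternary stereocentre C-2. Dehydrogenation to the 2H-chromene, unmasking of the ynone and cis-selective semihydrogenation finish the synthesis.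

Key step: step 9

Assumption: the sense of induction of the chiral lithium amide (step 5) and of the chiral carbene (step 9) cannot be assigned with certainty in advance; the amide enantiomer named is the one expected to give the required isomer, the carbene is defined as the enantiomer that gives 20, and both antipodes of each are equally accessible.

Step 1
Reactants: 1 4-methoxy-2-methylphenol
Product: 2 2-bromo-4-methoxy-6-methylphenol
Conditions: NBS (1.0 equiv), MeCN, 0 °C
Reagents that add atoms: N-bromosuccinimide, O=C1CCC(=O)N1Br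
Why: Electrophilic aromatic bromination, directed by the hydroxyl group to its only free ortho position (the para position carries OMe).

Step 2
Reactants: 2 2-bromo-4-methoxy-6-methylphenol; 3 4-bromo-2-methylbut-1-ene
Product: 5 4-methoxy-2-methyl-6-(3-methylbut-3-en-1-yl)phenol, via (3-methylbut-3-en-1-yl)zinc bromide 4 (not isolated)
Conditions: 3, Zn dust, LiCl, THF, 40 °C; then 2, Pd(OAc)2 (2 mol %), SPhos (4 mol %), THF, 50 °C
Reagents that add atoms: none
Why: Negishi cross-coupling of a primary alkylzinc halide with an aryl bromide, which tolerates the free phenol when the zinc reagent is used in excess.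

Step 3
Reactants: 6 cis-1,5-dimethylbicyclo[3.3.0]octane-3,7-dione
Product: 7 cis-1,5-dimethylbicyclo[3.3.0]octane-3,7-dione mono(ethylene ketal)
Conditions: ethylene glycol (1.0 equiv), p-TsOH (cat.), benzene, reflux, Dean–Stark; unreacted 6 and bis-ketal are recycled
Reagents that add atoms: ethylene glycol, OCCO
Why: Acid-catalysed ketalisation; the two carbonyl groups are equivalent, so one equivalent of diol should give the mono-ketal as the main separable component.

Step 4
Reactants: 7 cis-1,5-dimethylbicyclo[3.3.0]octane-3,7-dione mono(ethylene ketal)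
Product: 10 cis-1,5-dimethylbicyclo[3.3.0]octan-3-one (meso), via hydrazone 8 (not isolated), via deoxygenated ketal 9 (not isolated)
Conditions: N2H4·H2O, KOH, diethylene glycol, 130 then 200 °C; then 2 M HCl, THF, 25 °C
Reagents that add atoms: water, O
Why: Wolff–Kishner reduction (Huang-Minlon procedure) of the free ketone, which the base-stable ketal survives, followed by acid hydrolysis of the ketal; no stereocentre is touched.

Step 5
Reactants: 10 cis-1,5-dimethylbicyclo[3.3.0]octan-3-one
Product: 11 (1R,5S)-1,5-dimethyl-3-(trimethylsilyloxy)bicyclo[3.3.0]oct-2-ene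
Conditions: (R,R)-bis(1-phenylethyl)amine hydrochloride, n-BuLi (2 equiv), THF, −78 to 0 °C; then TMSCl, 10, −100 °C
Reagents that add atoms: chlorotrimethylsilane, C[Si](C)(C)Cl
Why: Enantioselective deprotonation of a meso ketone by a C2-symmetric chiral lithium amide with in-situ silyl trapping; the base distinguishes the two enantiotopic α-methylene groups and so fixes the absolute configuration of both quaternary carbons at once.

Step 6
Reactants: 11 (1R,5S)-1,5-dimethyl-3-(trimethylsilyloxy)bicyclo[3.3.0]oct-2-ene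
Product: 13 2-[(1S,2S)-2-formyl-1,2-dimethylcyclopentyl]acetic acid, via trimethylsilyl ester 12 (not isolated)
Conditions: O3, CH2Cl2, −78 °C; Me2S, −78 to 25 °C; aqueous work-up
Reagents that add atoms: ozone, O=[O+][O-]
Why: Ozonolysis of the silyl enol ether turns the vinylic CH into the aldehyde on one quaternary carbon and the silyloxy carbon into the acid on the CH2 of the other; the cis relation of the two arms comes from the ring fusion.

Step 7
Reactants: 13 2-[(1S,2S)-2-formyl-1,2-dimethylcyclopentyl]acetic acid; 14 2-methylbut-3-yn-2-ol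
Product: 18 2-[(1S,2S)-1,2-dimethyl-2-[4-methyl-1,4-bis(triethylsilyloxy)pent-2-yn-1-yl]cyclopentyl]acetic acid (both epimers at the new carbinol carbon), via dilithiated alkynol 15 (not isolated), via trilithium hydroxy carboxylate 16 (not isolated), via tris(triethylsilyl) derivative 17 (not isolated)
Conditions: 14 (3 equiv), n-BuLi (6 equiv), THF, −78 to 0 °C; 13, −78 to 0 °C; TESOTf (5 equiv), −78 to 0 °C; aqueous NaHCO3, then pH 4
Reagents that add atoms: triethylsilyl trifluoromethanesulfonate, CC[Si](CC)(CC)OS(=O)(=O)C(F)(F)F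
Why: 1,2-Addition of a lithium acetylide to the non-enolisable aldehyde (the carboxylate is a spectator) and silylation of both alkoxides; the silyl ester is hydrolysed on work-up, and the new carbinol centre forms as an epimer mixture that is oxidised to the ketone in step 12.

Step 8
Reactants: 18 the bis(silyl ether) acid; 5 4-methoxy-2-methyl-6-(3-methylbut-3-en-1-yl)phenol
Product: 19 4-methoxy-2-methyl-6-(3-methylbut-3-en-1-yl)phenyl 2-[(1S,2S)-1,2-dimethyl-2-[4-methyl-1,4-bis(triethylsilyloxy)pent-2-yn-1-yl]cyclopentyl]acetate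
Conditions: DIC, DMAP (cat.), CH2Cl2, 25 °C
Reagents that add atoms: none
Why: Steglich esterification; the aryl ester is the temporary tether that places the acyl carbon and the phenol oxygen next to the alkene.

Step 9
Reactants: 19 the aryl ester
Product: 20 1-[(2S)-6-methoxy-2,8-dimethyl-3,4-dihydro-2H-chromen-2-yl]-3-[(1S,2S)-1,2-dimethyl-2-[4-methyl-1,4-bis(triethylsilyloxy)pent-2-yn-1-yl]cyclopentyl]propan-2-one
Conditions: Pd2(dba)3 (5 mol %), free carbene 1,3-bis[2,6-bis(1-phenylethyl)-4-methylphenyl]-4,5-dihydroimidazol-2-ylidene (12 mol %; all four stereocentres alike, of the sense that gives the (2S)-chroman), toluene, 100 °C, sealed vessel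
Reagents that add atoms: none
Why: Proposed new method: zerovalent palladium on the bulky carbene, held near the ester by the pendant alkene, should insert into the C(acyl)–O bond of the aryl ester; the 1,1-disubstituted alkene then inserts into the Pd–O bond by a chair-like syn-oxypalladation (6-exo-trig closure of the pyran ring), and C(sp3)–C(acyl) reductive elimination forms the CH2–C(=O) bond and returns the catalyst. The closest known reaction types are the chelation-assisted iridium- and rhodium-catalysed intramolecular alkene oxyacylation of aryl esters, the acyl C–O oxidative addition of aryl esters to palladium–carbene catalysts in ketone-forming cross-couplings, and the palladium-catalysed carboetherification of 2-(3-methylbut-3-enyl)phenols to 2,2-disubstituted chromans. The new quaternary centre C-2 is set in the oxypalladation, where the C2-symmetric carbene should differentiate the alkene faces (catalyst control; the cyclopentane centres are remote). Because the acyl part is enantiopure, any minor C-2 epimer is a diastereomer and can be removed by chromatography. The step needs C(acyl)–O rather than C(aryl)–O insertion (favoured by the carbene ligand and the electron-rich arene), retention of CO in the acylpalladium species (closed vessel, moderate temperature) and no alkene isomerisation before cyclisation.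

Step 10
Reactants: 20 the chroman ketone
Product: 21 1-[(2R)-6-methoxy-2,8-dimethyl-2H-chromen-2-yl]-3-[(1S,2S)-1,2-dimethyl-2-[4-methyl-1,4-bis(triethylsilyloxy)pent-2-yn-1-yl]cyclopentyl]propan-2-one
Conditions: DDQ (1.5 equiv), benzene, 80 °C
Reagents that add atoms: none
Why: DDQ dehydrogenation of a chroman to a 2H-chromene by hydride abstraction at the benzylic C-4 (cation stabilised by O-1) and loss of the C-3 proton; C-2 is untouched, and its descriptor changes from S to R only through the priority rules.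

Step 11
Reactants: 21 the bis(silyl ether) chromene
Product: 22 1-[(2R)-6-methoxy-2,8-dimethyl-2H-chromen-2-yl]-3-[(1S,2S)-2-(1,4-dihydroxy-4-methylpent-2-yn-1-yl)-1,2-dimethylcyclopentyl]propan-2-one (both carbinol epimers)
Conditions: HF·pyridine, pyridine, THF, 0 to 25 °C
Reagents that add atoms: none
Why: Fluoride-mediated cleavage of both triethylsilyl ethers under buffered, non-basic conditions, which avoids retro-oxa-Michael opening of the β-aryloxy ketone.

Step 12
Reactants: 22 the diol
Product: 23 1-[(1S,2S)-2-{3-[(2R)-6-methoxy-2,8-dimethyl-2H-chromen-2-yl]-2-oxopropyl}-1,2-dimethylcyclopentyl]-4-hydroxy-4-methylpent-2-yn-1-one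
Conditions: Dess–Martin periodinane, CH2Cl2, 0 to 25 °C
Reagents that add atoms: none
Why: Dess–Martin oxidation of the secondary propargylic alcohol to the ynone; the tertiary alcohol cannot be oxidised, and both carbinol epimers converge on one compound.

Step 13
Reactants: 23 the ynone
Product: 24 (Z)-1-[(1S,2S)-2-{3-[(2R)-6-methoxy-2,8-dimethyl-2H-chromen-2-yl]-2-oxopropyl}-1,2-dimethylcyclopentyl]-4-hydroxy-4-methylpent-2-en-1-one (CNP0137762.2)
Conditions: H2 (1 atm), Pd/CaCO3 poisoned with Pb(OAc)2 (Lindlar catalyst), quinoline, EtOAc, 0 °C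
Reagents that add atoms: none
Why: Lindlar semihydrogenation delivers both hydrogens to one face of the alkyne and should give the Z-enone; the conjugated chromene double bond is expected to be left intact.

**Compound list**

1 | 4-methoxy-2-methylphenol | COc1ccc(O)c(C)c1 | starting material
2 | 2-bromo-4-methoxy-6-methylphenol | COc1cc(C)c(O)c(Br)c1 | intermediate
3 | 4-bromo-2-methylbut-1-ene | C=C(C)CCBr | starting material
4 | (3-methylbut-3-en-1-yl)zinc bromide | C=C(C)CC[Zn]Br | intermediate
5 | 4-methoxy-2-methyl-6-(3-methylbut-3-en-1-yl)phenol | COc1cc(C)c(O)c(CCC(C)=C)c1 | intermediate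
6 | cis-1,5-dimethylbicyclo[3.3.0]octane-3,7-dione (meso) | O=C2C[C@]1(C)CC(=O)C[C@]1(C)C2 | starting material
7 | cis-1,5-dimethylbicyclo[3.3.0]octane-3,7-dione mono(ethylene ketal) | O=C2C[C@]1(C)CC3(OCCO3)C[C@]1(C)C2 | intermediate
8 | hydrazone of 7 | NN=C2C[C@]1(C)CC3(OCCO3)C[C@]1(C)C2 | intermediate
9 | ethylene ketal of cis-1,5-dimethylbicyclo[3.3.0]octan-3-one | C2C[C@]1(C)CC3(OCCO3)C[C@]1(C)C2 | intermediate
10 | cis-1,5-dimethylbicyclo[3.3.0]octan-3-one (meso) | O=C2C[C@]1(C)CCC[C@]1(C)C2 | intermediate
11 | (1R,5S)-1,5-dimethyl-3-(trimethylsilyloxy)bicyclo[3.3.0]oct-2-ene | C[Si](C)(C)OC1=C[C@@]2(C)CCC[C@@]2(C)C1 | intermediate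
12 | trimethylsilyl 2-[(1S,2S)-2-formyl-1,2-dimethylcyclopentyl]acetate | C[Si](C)(C)OC(=O)C[C@]1(C)CCC[C@]1(C)C=O | intermediate
13 | 2-[(1S,2S)-2-formyl-1,2-dimethylcyclopentyl]acetic acid | OC(=O)C[C@]1(C)CCC[C@]1(C)C=O | intermediate
14 | 2-methylbut-3-yn-2-ol | CC(C)(O)C#C | starting material
15 | dilithiated 2-methylbut-3-yn-2-ol (lithium alkoxide, lithium acetylide) | [Li]C#CC(C)(C)O[Li] | intermediate
16 | trilithium salt of 2-[(1S,2S)-2-(1,4-dihydroxy-4-methylpent-2-yn-1-yl)-1,2-dimethylcyclopentyl]acetic acid (both carbinol epimers) | [Li]OC(=O)C[C@]1(C)CCC[C@]1(C)C(O[Li])C#CC(C)(C)O[Li] | intermediate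
17 | triethylsilyl 2-[(1S,2S)-1,2-dimethyl-2-[4-methyl-1,4-bis(triethylsilyloxy)pent-2-yn-1-yl]cyclopentyl]acetate (both carbinol epimers) | CC[Si](CC)(CC)OC(=O)C[C@]1(C)CCC[C@]1(C)C(O[Si](CC)(CC)CC)C#CC(C)(C)O[Si](CC)(CC)CC | intermediate
18 | 2-[(1S,2S)-1,2-dimethyl-2-[4-methyl-1,4-bis(triethylsilyloxy)pent-2-yn-1-yl]cyclopentyl]acetic acid (both carbinol epimers) | OC(=O)C[C@]1(C)CCC[C@]1(C)C(O[Si](CC)(CC)CC)C#CC(C)(C)O[Si](CC)(CC)CC | intermediate
19 | 4-methoxy-2-methyl-6-(3-methylbut-3-en-1-yl)phenyl ester of 18 (both carbinol epimers) | COc1cc(C)c(OC(=O)C[C@]2(C)CCC[C@]2(C)C(O[Si](CC)(CC)CC)C#CC(C)(C)O[Si](CC)(CC)CC)c(CCC(C)=C)c1 | intermediate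
20 | 1-[(2S)-6-methoxy-2,8-dimethyl-3,4-dihydro-2H-chromen-2-yl]-3-[(1S,2S)-1,2-dimethyl-2-[4-methyl-1,4-bis(triethylsilyloxy)pent-2-yn-1-yl]cyclopentyl]propan-2-one (both carbinol epimers) | COc1cc(C)c2c(c1)CC[C@@](C)(CC(=O)C[C@]1(C)CCC[C@]1(C)C(O[Si](CC)(CC)CC)C#CC(C)(C)O[Si](CC)(CC)CC)O2 | intermediate
21 | 1-[(2R)-6-methoxy-2,8-dimethyl-2H-chromen-2-yl]-3-[(1S,2S)-1,2-dimethyl-2-[4-methyl-1,4-bis(triethylsilyloxy)pent-2-yn-1-yl]cyclopentyl]propan-2-one (both carbinol epimers) | COc1cc(C)c2c(c1)C=C[C@@](C)(CC(=O)C[C@]1(C)CCC[C@]1(C)C(O[Si](CC)(CC)CC)C#CC(C)(C)O[Si](CC)(CC)CC)O2 | intermediate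
22 | 1-[(2R)-6-methoxy-2,8-dimethyl-2H-chromen-2-yl]-3-[(1S,2S)-2-(1,4-dihydroxy-4-methylpent-2-yn-1-yl)-1,2-dimethylcyclopentyl]propan-2-one (both carbinol epimers) | COc1cc(C)c2c(c1)C=C[C@@](C)(CC(=O)C[C@]1(C)CCC[C@]1(C)C(O)C#CC(C)(C)O)O2 | intermediate
23 | 1-[(1S,2S)-2-{3-[(2R)-6-methoxy-2,8-dimethyl-2H-chromen-2-yl]-2-oxopropyl}-1,2-dimethylcyclopentyl]-4-hydroxy-4-methylpent-2-yn-1-one | COc1cc(C)c2c(c1)C=C[C@@](C)(CC(=O)C[C@]1(C)CCC[C@]1(C)C(=O)C#CC(C)(C)O)O2 | intermediate
24 | (Z)-1-[(1S,2S)-2-{3-[(2R)-6-methoxy-2,8-dimethyl-2H-chromen-2-yl]-2-oxopropyl}-1,2-dimethylcyclopentyl]-4-hydroxy-4-methylpent-2-en-1-one | COc1cc(C)c2c(c1)C=C[C@@](C)(CC(=O)C[C@]1(C)CCC[C@]1(C)C(=O)/C=C\C(C)(C)O)O2 | target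

**Total step count:** 13. **Longest linear sequence:** 11 steps (steps 3 to 13, from 6).

**Steps most likely to fail**

Step 9 (proposed new method). The electron-rich, doubly ortho-substituted aryl ester may resist C(acyl)–O insertion, the acylpalladium species may lose CO, or face selection at the alkene may be poor. The fallback uses known chemistry, sets out from 5 and 18, and returns at 20. Phenol 5 is cyclised by the enantioselective domino Wacker cyclisation–methoxycarbonylation [Pd(OCOCF3)2, (S,S)-Bn-BOXAX, p-benzoquinone, CO (1 atm), MeOH, 25 °C], which should give methyl 2-[(2S)-6-methoxy-2,8-dimethylchroman-2-yl]acetate F1. Saponification (LiOH, THF–H2O) gives 2-[(2S)-6-methoxy-2,8-dimethylchroman-2-yl]acetic acid F2, and N-hydroxyphthalimide with DIC gives its N-acyloxyphthalimide ester F3. Acid 18 is converted with 2,2'-dipyridyl disulfide and PPh3 into its S-(2-pyridyl) thioester F4. Nickel-catalysed decarboxylative cross-electrophile coupling of F3 with F4 [NiCl2(dme), 4,4'-di-tert-butyl-2,2'-bipyridine, Zn, THF–DMA, 25 °C] joins the chroman-2-ylmethyl radical to the acylnickel species, forms the same CH2–C(=O) bond and should give 20.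

Step 5. Discrimination between the two enantiotopic methylene groups may be low, or the opposite sense may be obtained, at these hindered neopentyl positions. The fallback sets out from 10 and returns at 13. Ketone 10 is ketalised with (2R,4R)-pentane-2,4-diol (p-TsOH, benzene, reflux) to the chiral spiro ketal F5. Triisobutylaluminium (CH2Cl2, 0 °C) should open the ketal diastereoselectively, with elimination, to the hydroxyalkyl enol ether (2R,4R)-4-{[(1R,5S)-1,5-dimethylbicyclo[3.3.0]oct-2-en-3-yl]oxy}pentan-2-ol F6. Ozonolysis (O3, CH2Cl2, −78 °C; Me2S) gives (2R,4R)-4-hydroxypentan-2-yl 2-[(1S,2S)-2-formyl-1,2-dimethylcyclopentyl]acetate F7, and LiOH (THF–H2O, 0 °C) releases 13.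

Step 10. Hydride abstraction may compete at the 8-methyl group, or the electron-rich arene may be over-oxidised. The fallback sets out from 20 and returns at 21. Radical benzylic bromination (NBS, dibenzoyl peroxide, PhCF3, 80 °C) should give the 4-bromochroman F8, and loss of HBr on warming with Li2CO3 and LiBr in DMF gives 21.

**Further compounds**

F1 | step 9 | methyl 2-[(2S)-6-methoxy-2,8-dimethylchroman-2-yl]acetate | COc1cc(C)c2c(c1)CC[C@@](C)(CC(=O)OC)O2
F2 | step 9 | 2-[(2S)-6-methoxy-2,8-dimethylchroman-2-yl]acetic acid | COc1cc(C)c2c(c1)CC[C@@](C)(CC(=O)O)O2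
F3 | step 9 | 1,3-dioxoisoindolin-2-yl 2-[(2S)-6-methoxy-2,8-dimethylchroman-2-yl]acetate | COc1cc(C)c2c(c1)CC[C@@](C)(CC(=O)ON3C(=O)c4ccccc4C3=O)O2
F4 | step 9 | S-(pyridin-2-yl) thioester of 18 (both carbinol epimers) | O=C(Sc1ccccn1)C[C@]1(C)CCC[C@]1(C)C(O[Si](CC)(CC)CC)C#CC(C)(C)O[Si](CC)(CC)CC
F5 | step 5 | (2R,4R)-pentane-2,4-diyl ketal of 10 | C[C@@H]1C[C@@H](C)OC2(O1)C[C@]3(C)CCC[C@]3(C)C2
F6 | step 5 | (2R,4R)-4-{[(1R,5S)-1,5-dimethylbicyclo[3.3.0]oct-2-en-3-yl]oxy}pentan-2-ol | C[C@@H](O)C[C@@H](C)OC1=C[C@@]2(C)CCC[C@@]2(C)C1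
F7 | step 5 | (2R,4R)-4-hydroxypentan-2-yl 2-[(1S,2S)-2-formyl-1,2-dimethylcyclopentyl]acetate | C[C@@H](O)C[C@@H](C)OC(=O)C[C@]1(C)CCC[C@]1(C)C=O
F8 | step 10 | 4-bromo derivative of 20 (either configuration at C-4, both carbinol epimers) | COc1cc(C)c2c(c1)C(Br)C[C@@](C)(CC(=O)C[C@]1(C)CCC[C@]1(C)C(O[Si](CC)(CC)CC)C#CC(C)(C)O[Si](CC)(CC)CC)O2
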